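**Plan**

1. Retrosynthesis: cut the C11–O aryl ether (umbelliferone), then C9–C11 (one carbon added to a C9 ketone), then together C1–C2 and C3–C4 of ring A, then C10–C1 and C10–CH3 (two α'-alkylations); this leaves (S)-carvone as ring B.
2. Forward: carvone already holds ring B with CH3-8, the C7=C8 bond, the C9 carbonyl, the C5 stereocenter and, as its isopropenyl group, C4 with one of its methyls. Methylation, then hydroxymethylation and oxidation at the α'-carbon, make C10 (CH3 and CHO = C1).
3. Ring A then forms in one operation. The feature used: C4 (quaternary, two methyls, next to the oxygenated C3) and C1 (a CH2 on quaternary C10) are 1,4-related across the C5–C10 bond. A hydrogen-atom-transfer-initiated radical–polar crossover annulation inserts a two-carbon enal (C2–C3, oxygen on C3) between a C4 radical made from the isopropenyl group and the C1 aldehyde.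
4. Helpers: the formyl group on C2 and the hydroxyl on C1 leave by dehydration, decarbonylation and hydrogenation; the silyl group on O-3 leaves with fluoride; C3 passes through a ketone.
5. Stereochemistry: C5 from (S)-carvone; C10 by enolate attack anti to the isopropenyl group; C3 by axial hydride addition to the 3-ketone (equatorial OH, cis to CH3-10); C9 by hydroboration anti to CH3-10.
6. Ring B is completed late (C9=CH2, hydroboration) and the coumarin is attached last by Mitsunobu etherification.

Key step: step 5

Remark: drimane numbering is used (ring A = C1–C5 and C10, ring B = C5–C10, C11 on C9). The target is read as the ent-drimane (3R,5S,9R,10R), with 3-OAc, CH3-10 and C11 on one face and H-5 on the other; reagents without a number are commercial.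

**Step 1**
Reactants: 1 (S)-(+)-carvone
Product: 3 6-methylcarvone [(5S)-2,6-dimethyl-5-(prop-1-en-2-yl)cyclohex-2-en-1-one; both C6 epimers], via lithium dienolate 2 (not isolated)
Conditions: LiN(iPr)2, THF, −78 °C; MeI, −78 → 0 °C
Reagents that add atoms: iodomethane, CI
Why: Kinetic α'-deprotonation of the enone gives the cross-conjugated lithium dienolate 2, whose C-alkylation by iodomethane (enolate alkylation) should give 3; the new C6 center may form as both epimers because the next step makes this carbon quaternary.

**Step 2**
Reactants: 3 6-methylcarvone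
Product: 5 (5R,6S)-6-(hydroxymethyl)-2,6-dimethyl-5-(prop-1-en-2-yl)cyclohex-2-en-1-one (CH2OH trans to isopropenyl), via lithium dienolate 4 (not isolated)
Conditions: LiN(iPr)2, THF, −78 °C; monomeric CH2O (from cracked paraformaldehyde), −78 °C; aq NH4Cl
Reagents that add atoms: formaldehyde, C=O
Why: The α'-enolate 4 should add to formaldehyde (aldol addition) on the face anti to the neighbouring isopropenyl group, the general facial preference in the second α'-alkylation of 6-substituted carvones, which sets the future C10 with CH2OH (future C1) trans and CH3 cis to the isopropenyl group.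

**Step 3**
Reactants: 5 hydroxymethyl ketone
Product: 6 (1S,6R)-1,3-dimethyl-2-oxo-6-(prop-1-en-2-yl)cyclohex-3-ene-1-carbaldehyde
Conditions: DMP (1,1,1-triacetoxy-1,1-dihydro-1,2-benziodoxol-3(1H)-one), CH2Cl2, rt
Reagents that add atoms: none
Why: The hypervalent iodine reagent oxidises the neopentyl primary alcohol under neutral conditions, so the non-enolisable β-keto aldehyde should form without retro-aldol loss of formaldehyde (alcohol oxidation).

**Step 4**
Reactants: 7 malondialdehyde tetrabutylammonium salt
Product: 8 (E)-3-[(tert-butyldimethylsilyl)oxy]prop-2-enal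
Conditions: TBSCl, CH2Cl2, 0 °C → rt
Reagents that add atoms: tert-butyldimethylsilyl chloride, CC(C)(C)[Si](C)(C)Cl
Why: O-Silylation of the delocalised malondialdehyde enolate should give the vinylogous silyl ester with the E geometry of the W-shaped anion (enolate O-silylation).

**Step 5**
Reactants: 6 keto aldehyde; 8 silyloxy enal
Product: 9 3-[(tert-butyldimethylsilyl)oxy]-1-hydroxy-9-oxo-11-nor-ent-drim-7-ene-2-carbaldehyde (trans-fused; diastereomer mixture at C1/C2/C3)
Conditions: Fe(acac)3 (30 mol %), PhSiH2(OiPr), THF/i-PrOH, 0 °C → rt, 8 in excess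
Reagents that add atoms: none
Why: A trivalent iron hydride formed from Fe(acac)3 and the silane should transfer a hydrogen atom to the CH2 terminus of the isopropenyl group of 6, which makes the second C4 methyl and a tertiary C4 radical at once; this nucleophilic radical adds to the silyloxy-bearing β-carbon of 8 (C3–C4 bond), the α-formyl radical is reduced by divalent iron to an enolate, and its α-carbon (C2) attacks the C1 aldehyde in an intramolecular aldol addition (C1–C2 bond). The closest known reaction type is the hydrogen-atom-transfer-initiated radical–polar crossover annulation of alkenyl carbonyl compounds with unsaturated aldehydes (Giese addition, then aldol), and radical additions to the oxygen-bearing β-carbon of β-alkoxy acrylates are the precedent for the regiochemistry on this donor-substituted acceptor. Ring A closes in the aldol event as a 6-(enolexo)-exo-trig closure onto the aldehyde carbon, through a chair in which C4 and C1 are the trans-diequatorial arms already fixed on ring B, so the trans ring fusion (H-5 anti to CH3-10) is inherited from 6. The new centers C1, C2 and C3 are not controlled by the substrate (C3 is set in the intermolecular radical addition, C1 and C2 in the aldol) and need not be, because C1 and C2 end as CH2 and C3 passes through a ketone before step 10 fixes it. The step needs hydrogen-atom transfer to the 1,1-disubstituted alkene in preference to the conjugated trisubstituted C7=C8 bond and to the electron-poor acceptor, and aldol closure on the C1 aldehyde in preference to the hindered conjugated C9 ketone or to loss of silanolate from the enolate; the electron-rich, unhindered isopropenyl group, the higher electrophilicity of the aldehyde and an excess of 8 should secure this.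

**Step 6**
Reactants: 9 annulation product
Product: 11 3-[(tert-butyldimethylsilyl)oxy]-9-oxo-11-nor-ent-drima-1,7-diene-2-carbaldehyde (two C3 epimers), via C1 mesylate 10 (not isolated)
Conditions: MsCl, Et3N, CH2Cl2, 0 °C → rt
Reagents that add atoms: none
Why: Sulfonylation of the C1 hydroxyl to mesylate 10 and E1cB elimination through the aldehyde enolate should give the C1=C2 enal from every C1/C2 diastereomer, mesylate being a far better leaving group than the C3 silyloxy group (dehydration of an aldol).

**Step 7**
Reactants: 11 enal
Product: 13 3-hydroxy-11-nor-ent-drima-1,7-dien-9-one (two C3 epimers), via allylic silyl ether 12 (not isolated)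
Conditions: RhCl(PPh3)3 (1.1 equiv), PhCN, 130 °C; then Bu4NF, THF, rt
Reagents that add atoms: none
Why: Tsuji–Wilkinson decarbonylation (oxidative addition of rhodium into the formyl C–H bond, CO extrusion and C–H reductive elimination at the vinyl carbon) should remove the helper carbon and leave the C1=C2 alkene of 12, after which fluoride cleaves the Si–O bond to free the allylic C3 hydroxyl.

**Step 8**
Reactants: 13 allylic alcohol
Product: 14 11-nor-ent-drima-1,7-diene-3,9-dione
Conditions: DMP, CH2Cl2, rt
Reagents that add atoms: none
Why: Oxidation of the allylic alcohol should converge both C3 epimers on the single enone 14, which erases the C3 ambiguity left by step 5 (alcohol oxidation).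

**Step 9**
Reactants: 14 dienedione
Product: 15 11-nor-ent-drim-7-ene-3,9-dione
Conditions: H2 (1 atm), RhCl(PPh3)3 (cat), benzene/EtOH, rt
Reagents that add atoms: none
Why: Homogeneous hydrogenation with RhCl(PPh3)3 should saturate the cis-disubstituted C1=C2 bond of the ring A enone and leave the trisubstituted, α-methylated C7=C8 bond of the ring B enone, the selectivity known for 1,4-dien-3-ones with a quaternary C10 (chemoselective alkene hydrogenation).

**Step 10**
Reactants: 15 diketone
Product: 16 3-hydroxy-11-nor-ent-drim-7-en-9-one (OH equatorial, cis to CH3-10)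
Conditions: NaBH4, MeOH/CH2Cl2, −78 °C
Reagents that add atoms: none
Why: NaBH4 should reduce the saturated C3 ketone far faster than the conjugated C9 ketone flanked by quaternary C10 and C8, and hydride should enter C3 along the axial direction on the face opposite CH3-10 and the axial C4 methyl group, which gives the equatorial alcohol cis to CH3-10 as for 4,4-dimethyl-3-oxo terpenoids (diastereoselective carbonyl reduction).

**Step 11**
Reactants: 16 hydroxy enone
Product: 17 ent-drima-7,9(11)-dien-3-ol (OH cis to CH3-10)
Conditions: Ph3PCH3Br, KOtBu, toluene, 90 °C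
Reagents that add atoms: methyltriphenylphosphonium bromide (source of the ylide Ph3P=CH2), C[P+](c1ccccc1)(c1ccccc1)c1ccccc1.[Br-]
Why: Wittig methylenation with an excess of methylenetriphenylphosphorane at elevated temperature should convert the hindered C9 ketone, which has no α-hydrogen at C10, into the exocyclic C9=C11 alkene while the C3 hydroxyl is carried as its alkoxide.

**Step 12**
Reactants: 17 dienol
Product: 18 ent-drima-7,9(11)-dien-3-yl acetate
Conditions: Ac2O, pyridine, DMAP (cat), CH2Cl2, rt
Reagents that add atoms: acetic anhydride, CC(=O)OC(C)=O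
Why: DMAP-catalysed acylation with acetic anhydride should esterify the hindered equatorial C3 hydroxyl without touching the diene (esterification).

**Step 13**
Reactants: 18 diene acetate
Product: 20 3-acetoxy-ent-drim-7-en-11-ol (C11 cis to CH3-10), via B-alkyl-9-borabicyclononane 19 (not isolated)
Conditions: 9-BBN, THF, 0 °C → rt; then 30% H2O2, aq NaOAc, 0 °C → rt
Reagents that add atoms: hydrogen peroxide, OO
Why: 9-BBN should add only to the 1,1-disubstituted C9=C11 bond, with boron on C11 (borane 19) and hydrogen delivered to C9 from the face opposite the axial CH3-10, so that C11 ends cis to CH3-10, and buffered peroxide oxidation then replaces boron by hydroxyl while the acetate survives (hydroboration–oxidation).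

**Step 14**
Reactants: 20 primary alcohol; 21 umbelliferone (7-hydroxycoumarin)
Product: 22 (3R,5S,9R,10R)-3-acetoxy-ent-drim-7-en-11-yl 2-oxo-2H-chromen-7-yl ether (target)
Conditions: PPh3, DIAD, THF, 0 °C → rt
Reagents that add atoms: none
Why: Mitsunobu etherification should join the primary C11 alcohol to the acidic phenol of umbelliferone by SN2 displacement of the oxyphosphonium group, at a carbon that is not stereogenic.

**Compound list**

1 | (S)-(+)-carvone | CC1=CC[C@@H](CC1=O)C(C)=C | starting material
2 | lithium dienolate of 1 | [Li+].CC1=CC[C@@H](C=C1[O-])C(C)=C | intermediate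
3 | (5S)-2,6-dimethyl-5-(prop-1-en-2-yl)cyclohex-2-en-1-one (C6 epimers) | CC1=CC[C@@H](C(C)C1=O)C(C)=C | intermediate
4 | lithium dienolate of 3 | [Li+].CC1=CC[C@@H](C(C)=C1[O-])C(C)=C | intermediate
5 | (5R,6S)-6-(hydroxymethyl)-2,6-dimethyl-5-(prop-1-en-2-yl)cyclohex-2-en-1-one | OC[C@@]1(C)C(=O)C(C)=CC[C@@H]1C(C)=C | intermediate
6 | (1S,6R)-1,3-dimethyl-2-oxo-6-(prop-1-en-2-yl)cyclohex-3-ene-1-carbaldehyde | O=C[C@@]1(C)C(=O)C(C)=CC[C@@H]1C(C)=C | intermediate
7 | malondialdehyde tetrabutylammonium salt | [O-]/C=C/C=O.CCCC[N+](CCCC)(CCCC)CCCC | starting material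
8 | (E)-3-[(tert-butyldimethylsilyl)oxy]prop-2-enal | O=C/C=C/O[Si](C)(C)C(C)(C)C | intermediate
9 | 3-[(tert-butyldimethylsilyl)oxy]-1-hydroxy-9-oxo-11-nor-ent-drim-7-ene-2-carbaldehyde (C1/C2/C3 mixture) | O=CC1C(O)[C@@]2(C)C(=O)C(C)=CC[C@@H]2C(C)(C)C1O[Si](C)(C)C(C)(C)C | intermediate
10 | C1 methanesulfonate of 9 | O=CC1C(OS(C)(=O)=O)[C@@]2(C)C(=O)C(C)=CC[C@@H]2C(C)(C)C1O[Si](C)(C)C(C)(C)C | intermediate
11 | 3-[(tert-butyldimethylsilyl)oxy]-9-oxo-11-nor-ent-drima-1,7-diene-2-carbaldehyde (C3 epimers) | O=CC1=C[C@@]2(C)C(=O)C(C)=CC[C@@H]2C(C)(C)C1O[Si](C)(C)C(C)(C)C | intermediate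
12 | 3-[(tert-butyldimethylsilyl)oxy]-11-nor-ent-drima-1,7-dien-9-one (C3 epimers) | C1=C[C@@]2(C)C(=O)C(C)=CC[C@@H]2C(C)(C)C1O[Si](C)(C)C(C)(C)C | intermediate
13 | 3-hydroxy-11-nor-ent-drima-1,7-dien-9-one (C3 epimers) | OC1C=C[C@@]2(C)C(=O)C(C)=CC[C@@H]2C1(C)C | intermediate
14 | 11-nor-ent-drima-1,7-diene-3,9-dione | O=C1C=C[C@@]2(C)C(=O)C(C)=CC[C@@H]2C1(C)C | intermediate
15 | 11-nor-ent-drim-7-ene-3,9-dione | O=C1CC[C@@]2(C)C(=O)C(C)=CC[C@@H]2C1(C)C | intermediate
16 | 3-hydroxy-11-nor-ent-drim-7-en-9-one (OH cis to CH3-10) | O[C@@H]1CC[C@@]2(C)C(=O)C(C)=CC[C@@H]2C1(C)C | intermediate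
17 | ent-drima-7,9(11)-dien-3-ol (OH cis to CH3-10) | O[C@@H]1CC[C@@]2(C)C(=C)C(C)=CC[C@@H]2C1(C)C | intermediate
18 | ent-drima-7,9(11)-dien-3-yl acetate | CC(=O)O[C@@H]1CC[C@@]2(C)C(=C)C(C)=CC[C@@H]2C1(C)C | intermediate
19 | B-(3-acetoxy-ent-drim-7-en-11-yl)-9-borabicyclo[3.3.1]nonane | CC(=O)O[C@@H]1CC[C@@]2(C)[C@H](CB3C4CCCC3CCC4)C(C)=CC[C@@H]2C1(C)C | intermediate
20 | 3-acetoxy-ent-drim-7-en-11-ol | CC(=O)O[C@@H]1CC[C@@]2(C)[C@H](CO)C(C)=CC[C@@H]2C1(C)C | intermediate
21 | umbelliferone (7-hydroxycoumarin) | Oc1ccc2ccc(=O)oc2c1 | starting material
22 | (3R,5S,9R,10R)-3-acetoxy-ent-drim-7-en-11-yl 2-oxo-2H-chromen-7-yl ether | CC(=O)O[C@@H]1CC[C@@]2(C)[C@H](COc3ccc4ccc(=O)oc4c3)C(C)=CC[C@@H]2C1(C)C | target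

**Step count and risks**

Total step count: 14. Longest linear sequence: 13 steps (steps 1–3 and 5–14, from 1 to 22); step 4 is a one-step side branch.

Steps most likely to fail:

1. Step 5 (annulation). The tertiary radical may add too slowly to the donor-substituted β-carbon of 8 and be reduced instead. Acceptor 8 may itself be consumed by hydrogen-atom transfer. The enolate may lose silanolate by β-elimination before the aldol closure. Fallback: starting from 6, the same annulation would be run with plain acrolein, the acceptor class for which it is established, to give the hydroxy aldehyde F1. Mesylation and elimination (MsCl, Et3N) would give the enal F2, and decarbonylation with RhCl(PPh3)3 the dienone F3. Allylic oxidation of the only allylic CH2 next to the ring A alkene (C3) with CrO3 and 3,5-dimethylpyrazole would return to the route at 14. The C3 oxygen is then introduced by C–H oxidation after ring closure instead of travelling with the two-carbon unit.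

2. Step 14 (etherification). The activated, β-branched homoallylic oxyphosphonium may eliminate to the 7,9(11)-diene faster than the weakly nucleophilic phenoxide substitutes. Fallback: starting from 20, the C–O bond would be formed from the aryl side by palladium-catalysed coupling with 7-bromocoumarin ([Pd(allyl)Cl]2, RockPhos, Cs2CO3, toluene, 90 °C). This gives 22 directly, with no new intermediate.

3. Step 11 (methylenation). The ylide may fail to add to the conjugated carbonyl flanked by quaternary C10 and C8, and may instead deprotonate C6 to a dienolate. Fallback: starting from 16, the small, weakly basic reagent from Me3SiCH2Li and CeCl3 would add to C9 to give the β-hydroxysilane F4. Elimination with KH in THF (Peterson olefination) would return to the route at 17.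

**Further compounds**

F1 | step 5 | 1-hydroxy-9-oxo-11-nor-ent-drim-7-ene-2-carbaldehyde (C1/C2 mixture) | O=CC1C(O)[C@@]2(C)C(=O)C(C)=CC[C@@H]2C(C)(C)C1
F2 | step 5 | 9-oxo-11-nor-ent-drima-1,7-diene-2-carbaldehyde | O=CC1=C[C@@]2(C)C(=O)C(C)=CC[C@@H]2C(C)(C)C1
F3 | step 5 | 11-nor-ent-drima-1,7-dien-9-one | C1=C[C@@]2(C)C(=O)C(C)=CC[C@@H]2C(C)(C)C1
F4 | step 11 | 9-[(trimethylsilyl)methyl]-11-nor-ent-drim-7-ene-3,9-diol | O[C@@H]1CC[C@@]2(C)C(O)(C[Si](C)(C)C)C(C)=CC[C@@H]2C1(C)C
F0 | step 14 | none | none
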